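## Analysis of the target

The target 13 is a 2-arylbenzofuran. In benzofuran numbering (O1, C2, C3, C3a, C4 to C7, C7a; ring A is the benzo ring, ring B the aryl group on C2), C3 carries a methoxy group, C5 a 3-methylbut-2-enyl (prenyl) group and C6 a hydroxyl, and ring B is a 2-hydroxy-4-methoxyphenyl group. The molecule has no stereocentre and no stereogenic double bond, so stereochemistry can arise only in intermediates. The sensitive parts are the prenyl alkene (acid closes it onto the neighbouring C6 hydroxyl, and electrophiles and oxidants attack it), the 3-methoxybenzofuran (an aromatic enol ether of a benzofuran-3-one) and two free phenols on electron-rich resorcinol-type rings. The main difficulty is the oxygen on C3, because most routes to 2-arylbenzofurans leave hydrogen there. In addition, four ring oxygens must end as two methyl ethers and two phenols, and the prenyl group must sit on C5 only. The plan rests on one feature: without the bonds O1–C2 and C3–OMe, C2 and C3 are the two alkene carbons of a stilbene that links rings A and B, and the target differs from that stilbene by the addition of two oxygen nucleophiles with loss of two electrons, followed by one dehydrogenation.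

## Retrosynthetic reasoning

13 to 12. The two phenols are set free last, from the bis(methoxymethyl) ether 12. The C6 oxygen is masked through the oxidative steps because a free hydroxyl para to C3a would open quinone methide and radical coupling pathways, and next to the prenyl group it would allow chromene formation. The ring B oxygen is masked so that only one phenol can close the furan ring. An acetal is preferred to a silyl ether, which could migrate to the benzylic anion needed on ring B, and to a benzyl ether, whose hydrogenolysis would saturate the prenyl group. The forward step must cleave two aryl acetals without touching the prenyl alkene or the C3 enol ether.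

12 to 11. The C2=C3 bond of the furan is traced back to the C2–H and C3–H bonds of the dihydrobenzofuran 11. This separates the placing of the two oxygens from the reaching of the aromatic oxidation level. The forward step is a dehydrogenation that must prefer the C2–H bond (next to O1 and benzylic to ring B) over the prenyl methylene. Both stereocentres of 11 vanish here, so 11 need not be one diastereomer.

11 to 10. The key disconnection cuts O1–C2 and C3–OMe. Cutting there, and not at C2–C1' or C3–C3a, returns the whole carbon skeleton as stilbene 10, so the ring-forming step makes only carbon–oxygen bonds. In the forward direction two electrons are taken from the hydroxystilbene, the ring A phenol adds to C2, and the solvent alcohol adds to C3. The gain is that the C3 oxygen arrives in the step that closes the ring, at a position the phenol cannot reach itself.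

10 to 4 and 9. The C2=C3 bond is cut by olefination: the aldehyde carbon of 4 becomes C3 and the phosphonate carbon of 9 becomes C2. This polarity is chosen because both halves come from commercially available salicylaldehydes, 1 and 5, and because the anion-bearing partner 9 then has no free phenol. The phenol of 4 is carried through as its phenoxide, which saves a protection and a deprotection.

4 to 2 and 3, and 2 to 1. The C5–CH2 bond is cut to the aryl bromide 2 and the prenyl stannane 3. The bromine of 1 marks C5 from the start, whereas electrophilic prenylation of a free resorcinol ring would have to choose between oxygen and two ring carbons. Bromide 2 comes from 1 by masking the hydroxyl para to the formyl group. The other hydroxyl, hydrogen-bonded to the aldehyde, stays free and becomes O1.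

9 to 7, 6 and 5. The carbon–phosphorus bond is cut to the benzylic bromide 8, which is made from alcohol 7 and used crude. Alcohol 7 comes from aldehyde 6 by reduction, and 6 from 5 by protection of its only phenol. The forward sequence must avoid acid throughout, because the acetal and the very electron-rich benzylic position are both acid-labile.

## Alternatives that were turned down

Alternative 1: Ring A is built last by benzannulation, cutting C4–C5 and C3a–C7a. In the forward key step the bis-silyl dienol ether 1-methoxy-7-methyl-1,3-bis(trimethylsilyloxy)octa-1,3,6-triene A1 and methyl propiolate A2 undergo a Diels–Alder reaction. The adduct aromatises by losing its C1 methoxy group and gives methyl 2,4-dihydroxy-5-(3-methylbut-2-enyl)benzoate A3.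
- For: the prenyl group is in the diene A1 before the ring exists, so its position is beyond doubt and no tin reagent is needed. The dienophile A2 is simple, its polarity fixes the orientation of the cycloaddition, and its ester carbon, which becomes C3, is at a useful oxidation level. On prenyl regiocontrol this plan is stronger than the chosen one, which depends on the regiochemistry of an allyl cross-coupling.
- Against: the key step makes a benzene ring whose substitution pattern is already available in 1, with a bromine at the right carbon. A1 reacts at a substituted diene terminus of undefined geometry. After A3 the real problem is untouched: C2, ring B, the O1–C2 bond and the C3 methyl ether would all still have to be added, probably through a hard benzylic deprotonation next to an electron-rich ring.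
- Comparison: the chosen route spends its key step on the furan ring and the C3 oxygen and reaches the target in nine steps.

Alternative 2: Ring B is built last, cutting C1'–C2', C2'–C3' and C4'–C5'. In the forward key step the diazo enone (E)-4-[6-(tert-butyldimethylsilyloxy)-3-methoxy-5-(3-methylbut-2-enyl)benzofuran-2-yl]-1-diazobut-3-en-2-one A4 is photolysed with methoxyethyne A5. A Wolff shift gives a vinylketene, which adds to A5 in a [2+2] fashion. Four-electron ring opening, six-electron ring closure and tautomerisation then give 2-[6-(tert-butyldimethylsilyloxy)-3-methoxy-5-(3-methylbut-2-enyl)benzofuran-2-yl]-5-methoxyphenol A6, the 6-O-silyl ether of the target.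
- For: the 2'-hydroxyl appears free and the 4'-methoxy group in place in one operation, with regiochemistry fixed by the polarity of ketene and alkyne. On oxygen differentiation in ring B this plan is stronger, since the chosen route needs a protecting group there.
- Against: ring B with exactly this pattern is commercially available as 5. A4 presupposes the complete 3-methoxy-5-prenylbenzofuran core with a two-carbon side chain, so the hard part of the target is moved into the preparation of the precursor. A5 is volatile and unstable. The photolysis has to spare an electron-rich benzofuran chromophore, an enone that can isomerise and a prenyl alkene that can add to the ketene. The silyl group of A6 must still be removed afterwards.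
- Comparison: the chosen route uses simple, separately made halves and puts its single uncertain step where the structural problem lies.

Alternative 3: All three bonds around the furan are cut at once, C3–C3a, C3–OMe and O1–C2. In the forward key step 4-(3-methylbut-2-enyl)benzene-1,3-diol A7, the glyoxal 2-[4-methoxy-2-(prop-2-enyloxy)phenyl]-2-oxoacetaldehyde A8 and the solvent alcohol condense under mild acid. Hydroxyalkylation of A7 by the aldehyde carbon, exchange of the benzylic hydroxyl for methoxy, and cyclodehydration of the phenol onto the ketone give 3-methoxy-2-[4-methoxy-2-(prop-2-enyloxy)phenyl]-5-(3-methylbut-2-enyl)benzofuran-6-ol A9, the 2'-O-allyl ether of the target.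
- For: it is by far the shortest and most convergent plan, it needs no oxidation step, and C3 arrives at the right oxidation level. On step economy it is clearly stronger than the chosen route.
- Against: A7 has two nucleophilic ring positions and two phenols. It is a free ortho-prenylphenol held in acid, which invites ring closure of the prenyl group. The benzylic cation at C3 can be taken by a second molecule of A7 instead of the alcohol. The ketone of A8 is deactivated by the ortho and para oxygens of ring B, so the cyclodehydration may stall or give way to aryl migration. A7 itself requires a regioselective prenylation, and the allyl group of A9 must still be removed.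
- Comparison: the chosen route gives positional certainty in its place. Every bond of the furan ring is dictated by where the free phenol and the alkene sit in 10, the prenyl position is fixed by the bromine of 1, and the risky step runs buffered and non-acidic with the sensitive phenols masked.

Key step: step 7

Assumption: the olefination of step 6 is written for the E isomer; any Z isomer formed is expected to enter step 7 equally, because the alkene radical cation loses its geometry, and the two stereocentres made in step 7 are racemic and serve only as a relay.

## Route

Step 1
Reactants: 1 5-bromo-2,4-dihydroxybenzaldehyde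
Product: 2 5-bromo-2-hydroxy-4-(methoxymethoxy)benzaldehyde
Conditions: MOMCl (1.05 equiv), K2CO3, acetone, 0 °C to rt
Reagents that add atoms: chloromethyl methyl ether, COCCl
Why: Williamson-type O-alkylation; the C2 hydroxyl is held in a hydrogen bond to the aldehyde and is less acidic than the C4 hydroxyl (para to the formyl group, ortho to bromine), so one equivalent of the chloride with a mild base should alkylate O4 only.

Step 2
Reactants: 2 5-bromo-2-hydroxy-4-(methoxymethoxy)benzaldehyde; 3 tributyl(3-methylbut-2-enyl)stannane
Product: 4 2-hydroxy-4-(methoxymethoxy)-5-(3-methylbut-2-enyl)benzaldehyde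
Conditions: Pd(PPh3)4 (5 mol %), DMF, 100 °C
Reagents that add atoms: none
Why: Stille coupling; zerovalent palladium inserts into the aryl bromide, the allylic stannane transmetallates, and reductive elimination at the unsubstituted allyl terminus should give the linear prenyl arene, with the free phenol and aldehyde tolerated under these neutral conditions.

Step 3
Reactants: 5 2-hydroxy-4-methoxybenzaldehyde
Product: 6 4-methoxy-2-(methoxymethoxy)benzaldehyde
Conditions: MOMCl, K2CO3, acetone, reflux
Reagents that add atoms: chloromethyl methyl ether, COCCl
Why: Williamson-type O-alkylation of the only phenol; warming overcomes the hydrogen bond to the aldehyde.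

Step 4
Reactants: 6 4-methoxy-2-(methoxymethoxy)benzaldehyde
Product: 7 [4-methoxy-2-(methoxymethoxy)phenyl]methanol
Conditions: NaBH4, MeOH, 0 °C
Reagents that add atoms: none
Why: Hydride reduction of the aldehyde to the benzylic alcohol; the acetal and the aryl ether are inert to NaBH4.

Step 5
Reactants: 7 [4-methoxy-2-(methoxymethoxy)phenyl]methanol
Product: 9 diethyl {[4-methoxy-2-(methoxymethoxy)phenyl]methyl}phosphonate, via 4-methoxy-2-(methoxymethoxy)benzyl bromide 8 (not isolated)
Conditions: CBr4, PPh3, CH2Cl2, 0 °C; pentane trituration and filtration; then P(OEt)3 (neat), 120 °C
Reagents that add atoms: carbon tetrabromide, BrC(Br)(Br)Br (bromine of 8); triethyl phosphite, CCOP(OCC)OCC (phosphonate group of 9)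
Why: Appel bromination followed by Michaelis–Arbuzov reaction; bromide 8 has ortho and para oxygen donors and ionises easily, so it is taken on crude, and neither stage produces acid that would cleave the acetal.

Step 6
Reactants: 4 2-hydroxy-4-(methoxymethoxy)-5-(3-methylbut-2-enyl)benzaldehyde; 9 diethyl {[4-methoxy-2-(methoxymethoxy)phenyl]methyl}phosphonate
Product: 10 (E)-5-(methoxymethoxy)-2-{2-[4-methoxy-2-(methoxymethoxy)phenyl]ethenyl}-4-(3-methylbut-2-enyl)phenol
Conditions: KOtBu (3 equiv), DMF, 0 °C to rt
Reagents that add atoms: none
Why: Horner–Wadsworth–Emmons olefination; the first equivalent of base turns 4 into its phenoxide, the benzylic phosphonate anion adds to the aldehyde, and reversible addition with elimination through the less hindered oxaphosphetane should favour the E-stilbene.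

Step 7
Reactants: 10 (E)-5-(methoxymethoxy)-2-{2-[4-methoxy-2-(methoxymethoxy)phenyl]ethenyl}-4-(3-methylbut-2-enyl)phenol
Product: 11 rac-(2S,3R)-3-methoxy-2-[4-methoxy-2-(methoxymethoxy)phenyl]-6-(methoxymethoxy)-5-(3-methylbut-2-enyl)-2,3-dihydrobenzofuran (trans; one enantiomer drawn)
Conditions: reticulated vitreous carbon anode, Pt cathode, undivided cell, constant current at low current density, about 2 F/mol; LiClO4 (0.1 M), 2,6-lutidine (3 equiv), MeOH/CH2Cl2 4:1, substrate about 0.01 M, 0 °C
Reagents that add atoms: methanol, CO
Why: Proposed new method: the tetra-oxygenated hydroxystilbene π-system of 10 should be the most easily oxidised part of the molecule, and loss of one electron at the anode gives a radical cation (or, if the phenol is oxidised first, a phenoxyl radical) in which C2 is electron-poor and stabilised by the para methoxy and ortho acetal oxygens of ring B. The ring A phenol oxygen adds to C2 and 2,6-lutidine takes the proton, the resulting C3 benzylic radical is oxidised at the anode to a cation stabilised by O1 and the C6 oxygen, and solvent methanol captures it; the balancing cathode reaction is hydrogen evolution. The closest known reaction types are the anodic 1,2-dimethoxylation of electron-rich stilbenes, the anodic cyclisation of alkene radical cations onto tethered hydroxyl groups with methanol as the terminating nucleophile, the anodic phenol–alkene [3+2] coupling and the PhI(OAc)2 cyclisation of 2-hydroxystilbenes to 2-arylbenzofurans; none of them has joined a phenol to C2 and an external alcohol to C3 of a 2-hydroxystilbene. The dihydrofuran ring closes through the O1–C2 bond in a formally 5-endo-trig mode, which is acceptable because the carbon attacked is a cationic centre of a radical cation and not a neutral alkene carbon. C2 becomes stereogenic in the ring closure and C3 when methanol approaches the planar cation anti to the C2 aryl group, so the trans racemate is expected by substrate control, but both centres are removed in step 8 and the ratio is of no consequence. Chemoselectivity for the stilbene over the prenyl alkene rests on the large expected gap in oxidation potential and is enforced by a low current density and a charge limited to about 2 F/mol. Regioselectivity rests on geometry and protection: the only free phenol sits on ring A and can reach C2 but not C3, while the ortho oxygen of ring B is capped. Capture of the C3 cation by methanol in preference to loss of the C2 proton, and survival of the C3 ether, rest on methanol being the solvent and on the buffer, and the high dilution holds back coupling of two radical cations.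

Step 8
Reactants: 11 rac-(2S,3R)-3-methoxy-2-[4-methoxy-2-(methoxymethoxy)phenyl]-6-(methoxymethoxy)-5-(3-methylbut-2-enyl)-2,3-dihydrobenzofuran
Product: 12 3-methoxy-2-[4-methoxy-2-(methoxymethoxy)phenyl]-6-(methoxymethoxy)-5-(3-methylbut-2-enyl)benzofuran
Conditions: DDQ (1.1 equiv), 2,6-di-tert-butylpyridine, 4 Å molecular sieves, CH2Cl2, 0 °C to rt
Reagents that add atoms: none
Why: Quinone dehydrogenation of a 2,3-dihydrobenzofuran; hydride abstraction from C2–H (next to O1 and benzylic to the para-methoxy ring B, the activation of a para-methoxybenzyl ether) or from C3–H gives an oxocarbenium ion that loses the neighbouring proton to the aromatic furan and so removes both stereocentres. The pyridine base and the sieves keep acid and water away so that methanol is not lost from C3, and the masked C6 oxygen blocks chromene formation at the prenyl group.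

Step 9
Reactants: 12 3-methoxy-2-[4-methoxy-2-(methoxymethoxy)phenyl]-6-(methoxymethoxy)-5-(3-methylbut-2-enyl)benzofuran
Product: 13 2-(2-hydroxy-4-methoxyphenyl)-3-methoxy-5-(3-methylbut-2-enyl)benzofuran-6-ol
Conditions: HCl (1.25 M in MeOH), 0 °C to rt
Reagents that add atoms: none
Why: Acid-catalysed methanolysis of both aryl acetals; in methanol the formaldehyde unit leaves as its dimethyl acetal instead of alkylating the electron-rich rings, any exchange at the C3 enol ether returns the same methoxy group, and the low temperature should keep the prenyl group from closing onto the freed C6 hydroxyl.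

## Compound list

1 | 5-bromo-2,4-dihydroxybenzaldehyde | O=Cc1cc(Br)c(O)cc1O | starting material
2 | 5-bromo-2-hydroxy-4-(methoxymethoxy)benzaldehyde | O=Cc1cc(Br)c(OCOC)cc1O | intermediate
3 | tributyl(3-methylbut-2-enyl)stannane | CCCC[Sn](CCCC)(CCCC)CC=C(C)C | starting material
4 | 2-hydroxy-4-(methoxymethoxy)-5-(3-methylbut-2-enyl)benzaldehyde | O=Cc1cc(CC=C(C)C)c(OCOC)cc1O | intermediate
5 | 2-hydroxy-4-methoxybenzaldehyde | COc1ccc(C=O)c(O)c1 | starting material
6 | 4-methoxy-2-(methoxymethoxy)benzaldehyde | COc1ccc(C=O)c(OCOC)c1 | intermediate
7 | [4-methoxy-2-(methoxymethoxy)phenyl]methanol | COc1ccc(CO)c(OCOC)c1 | intermediate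
8 | 4-methoxy-2-(methoxymethoxy)benzyl bromide | COc1ccc(CBr)c(OCOC)c1 | intermediate (not isolated)
9 | diethyl {[4-methoxy-2-(methoxymethoxy)phenyl]methyl}phosphonate | CCOP(=O)(Cc1ccc(OC)cc1OCOC)OCC | intermediate
10 | (E)-5-(methoxymethoxy)-2-{2-[4-methoxy-2-(methoxymethoxy)phenyl]ethenyl}-4-(3-methylbut-2-enyl)phenol | COCOc1cc(OC)ccc1/C=C/c1cc(CC=C(C)C)c(OCOC)cc1O | intermediate
11 | rac-(2S,3R)-3-methoxy-2-[4-methoxy-2-(methoxymethoxy)phenyl]-6-(methoxymethoxy)-5-(3-methylbut-2-enyl)-2,3-dihydrobenzofuran (trans, one enantiomer drawn) | COCOc1cc(OC)ccc1[C@@H]1Oc2cc(OCOC)c(CC=C(C)C)cc2[C@H]1OC | intermediate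
12 | 3-methoxy-2-[4-methoxy-2-(methoxymethoxy)phenyl]-6-(methoxymethoxy)-5-(3-methylbut-2-enyl)benzofuran | COCOc1cc(OC)ccc1-c1oc2cc(OCOC)c(CC=C(C)C)cc2c1OC | intermediate
13 | 2-(2-hydroxy-4-methoxyphenyl)-3-methoxy-5-(3-methylbut-2-enyl)benzofuran-6-ol | COc1ccc(-c2oc3cc(O)c(CC=C(C)C)cc3c2OC)c(O)c1 | target

## Step count and least certain steps

Total: 9 steps. The route is convergent. The longest linear sequence is 7 steps, from 5 through steps 3 to 9. The ring A branch (steps 1 and 2) joins at step 6.

Step 7 (key step, new method). Several processes could compete with the intended one. Solvent capture at C2 ahead of ring closure would add two methoxy groups without closing the ring. Loss of the C2 proton from the C3 cation, or acid-induced loss of methanol from the product, would lead to the benzofuran with hydrogen at C3. Coupling of radical cations or phenoxyl radicals would give dimers and foul the anode with polymer. Further oxidation of the product or of the prenyl alkene would set in if the potential drifts upwards. The fallback uses known chemistry and sets out from 10. Oxidative cyclisation with PhI(OAc)2 in MeCN at rt, the established closure of 2-hydroxystilbenes, should give 2-[4-methoxy-2-(methoxymethoxy)phenyl]-6-(methoxymethoxy)-5-(3-methylbut-2-enyl)benzofuran F1. Electrophilic bromination at the enol-ether-like C3 with N-bromosuccinimide in THF at −78 °C should give 3-bromo-2-[4-methoxy-2-(methoxymethoxy)phenyl]-6-(methoxymethoxy)-5-(3-methylbut-2-enyl)benzofuran F2. Ullmann-type methoxylation (CuI, NaOMe, MeOH/DMF, 110 °C) then returns the route at 12, so that step 8 is not needed. The price is that the C3 oxygen comes from a substitution, and the bromination must prefer C3 over the prenyl alkene.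

Step 8. The quinone may abstract hydride from the benzylic and allylic prenyl methylene, over-oxidise the very electron-rich benzofuran, or, through its acidic hydroquinone, cause loss of methanol before dehydrogenation. The fallback changes the order of events so that no prenyl group is present during either oxidation, and it sets out from 2. Olefination of 2 with 9 as in step 6 should give (E)-4-bromo-5-(methoxymethoxy)-2-{2-[4-methoxy-2-(methoxymethoxy)phenyl]ethenyl}phenol F3. Anodic cyclisation as in step 7 should give rac-(2S,3R)-5-bromo-3-methoxy-2-[4-methoxy-2-(methoxymethoxy)phenyl]-6-(methoxymethoxy)-2,3-dihydrobenzofuran F4. Dehydrogenation with DDQ should give 5-bromo-3-methoxy-2-[4-methoxy-2-(methoxymethoxy)phenyl]-6-(methoxymethoxy)benzofuran F5. Stille coupling of F5 with 3 (Pd(PPh3)4, DMF, 100 °C) returns the route at 12. Material that has only lost methanol is F1 and can be brought back through F2 as described for step 7.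

Step 9. Protic acid may close the prenyl group onto the freed C6 hydroxyl, protonate the C3 enol ether, or let formaldehyde-derived electrophiles attack the rings. The fallback replaces Brønsted acid solvolysis by a silyl triflate-mediated acetal cleavage and sets out from 12. Trimethylsilyl triflate with 2,2'-bipyridyl in CH2Cl2 at 0 °C should turn both aryl acetals into silyl ethers, giving 3-methoxy-2-[4-methoxy-2-(trimethylsilyloxy)phenyl]-5-(3-methylbut-2-enyl)-6-(trimethylsilyloxy)benzofuran F6. Addition of water hydrolyses F6 and returns the route at 13.

Step 6. The phenoxide of 4 deactivates the aldehyde, so addition may be slow. The Z isomer may form, or the phenoxide may attack phosphorus in the adduct. The fallback masks the phenol for the olefination and sets out from 4. Allyl bromide with K2CO3 in DMF should give 4-(methoxymethoxy)-5-(3-methylbut-2-enyl)-2-(prop-2-enyloxy)benzaldehyde F7. Olefination with 9 (KOtBu, THF) should give (E)-5-(methoxymethoxy)-2-{2-[4-methoxy-2-(methoxymethoxy)phenyl]ethenyl}-4-(3-methylbut-2-enyl)-1-(prop-2-enyloxy)benzene F8. Removal of the O-allyl group with Pd(PPh3)4 and morpholine in THF, which leaves the C-prenyl group alone, returns the route at 10.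

Step 2. Allyl transposition may give the branched 1,1-dimethylallyl isomer, the electron-rich bromide may undergo slow oxidative addition, and the stannane may be lost by protodestannylation. The fallback builds the prenyl group in two stages and sets out from 2. Stille coupling with allyltributylstannane (Pd(PPh3)4, DMF, 100 °C), which has no regiochemical ambiguity, should give 2-hydroxy-4-(methoxymethoxy)-5-(prop-2-enyl)benzaldehyde F9. Cross-metathesis with 2-methylbut-2-ene using the second-generation Grubbs catalyst (H2IMes)(PCy3)Cl2Ru=CHPh in CH2Cl2 at 40 °C returns the route at 4.

## Further compounds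

F1 | step 7 | 2-[4-methoxy-2-(methoxymethoxy)phenyl]-6-(methoxymethoxy)-5-(3-methylbut-2-enyl)benzofuran | COCOc1cc(OC)ccc1-c1cc2cc(CC=C(C)C)c(OCOC)cc2o1
F2 | step 7 | 3-bromo-2-[4-methoxy-2-(methoxymethoxy)phenyl]-6-(methoxymethoxy)-5-(3-methylbut-2-enyl)benzofuran | COCOc1cc(OC)ccc1-c1oc2cc(OCOC)c(CC=C(C)C)cc2c1Br
F3 | step 8 | (E)-4-bromo-5-(methoxymethoxy)-2-{2-[4-methoxy-2-(methoxymethoxy)phenyl]ethenyl}phenol | COCOc1cc(OC)ccc1/C=C/c1cc(Br)c(OCOC)cc1O
F4 | step 8 | rac-(2S,3R)-5-bromo-3-methoxy-2-[4-methoxy-2-(methoxymethoxy)phenyl]-6-(methoxymethoxy)-2,3-dihydrobenzofuran (trans, one enantiomer drawn) | COCOc1cc(OC)ccc1[C@@H]1Oc2cc(OCOC)c(Br)cc2[C@H]1OC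
F5 | step 8 | 5-bromo-3-methoxy-2-[4-methoxy-2-(methoxymethoxy)phenyl]-6-(methoxymethoxy)benzofuran | COCOc1cc(OC)ccc1-c1oc2cc(OCOC)c(Br)cc2c1OC
F6 | step 9 | 3-methoxy-2-[4-methoxy-2-(trimethylsilyloxy)phenyl]-5-(3-methylbut-2-enyl)-6-(trimethylsilyloxy)benzofuran | COc1ccc(-c2oc3cc(O[Si](C)(C)C)c(CC=C(C)C)cc3c2OC)c(O[Si](C)(C)C)c1
F7 | step 6 | 4-(methoxymethoxy)-5-(3-methylbut-2-enyl)-2-(prop-2-enyloxy)benzaldehyde | O=Cc1cc(CC=C(C)C)c(OCOC)cc1OCC=C
F8 | step 6 | (E)-5-(methoxymethoxy)-2-{2-[4-methoxy-2-(methoxymethoxy)phenyl]ethenyl}-4-(3-methylbut-2-enyl)-1-(prop-2-enyloxy)benzene | COCOc1cc(OC)ccc1/C=C/c1cc(CC=C(C)C)c(OCOC)cc1OCC=C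
F9 | step 2 | 2-hydroxy-4-(methoxymethoxy)-5-(prop-2-enyl)benzaldehyde | O=Cc1cc(CC=C)c(OCOC)cc1O
A1 | alternative 1 | 1-methoxy-7-methyl-1,3-bis(trimethylsilyloxy)octa-1,3,6-triene (alkene geometry not defined) | COC(O[Si](C)(C)C)=CC(O[Si](C)(C)C)=CCC=C(C)C
A2 | alternative 1 | methyl propiolate | C#CC(=O)OC
A3 | alternative 1 | methyl 2,4-dihydroxy-5-(3-methylbut-2-enyl)benzoate | COC(=O)c1cc(CC=C(C)C)c(O)cc1O
A4 | alternative 2 | (E)-4-[6-(tert-butyldimethylsilyloxy)-3-methoxy-5-(3-methylbut-2-enyl)benzofuran-2-yl]-1-diazobut-3-en-2-one | [N-]=[N+]=CC(=O)/C=C/c1oc2cc(O[Si](C)(C)C(C)(C)C)c(CC=C(C)C)cc2c1OC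
A5 | alternative 2 | methoxyethyne | COC#C
A6 | alternative 2 | 2-[6-(tert-butyldimethylsilyloxy)-3-methoxy-5-(3-methylbut-2-enyl)benzofuran-2-yl]-5-methoxyphenol | COc1ccc(-c2oc3cc(O[Si](C)(C)C(C)(C)C)c(CC=C(C)C)cc3c2OC)c(O)c1
A7 | alternative 3 | 4-(3-methylbut-2-enyl)benzene-1,3-diol | CC(C)=CCc1ccc(O)cc1O
A8 | alternative 3 | 2-[4-methoxy-2-(prop-2-enyloxy)phenyl]-2-oxoacetaldehyde | C=CCOc1cc(OC)ccc1C(=O)C=O
A9 | alternative 3 | 3-methoxy-2-[4-methoxy-2-(prop-2-enyloxy)phenyl]-5-(3-methylbut-2-enyl)benzofuran-6-ol | COc1ccc(-c2oc3cc(O)c(CC=C(C)C)cc3c2OC)c(OCC=C)c1
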